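The numbers in the tables come from a simulation on assumed constants.

At early times the eta run is still filling: G, E and D together read 83.8% of the L charged at 3.00 h and 93.7% at 5.00 h.

- eta: L 2.5 M; run made earlier
- flask: L 1.8 M; time 2.0 d

eta run (percent of the L charged)

| time / h | G / % | E / % | D / % |
|---|---|---|---|
| 3.00 | 4.6 | 46.1 | 33.1 |
| 5.00 | 8.0 | 50.0 | 35.7 |
| 8.00 | 12.0 | 50.3 | 36.7 |
| 15.0 | 13.5 | 49.6 | 35.8 |
| 25.0 | 14.4 | 50.9 | 36.0 |
| 40.0 | 13.8 | 49.9 | 36.5 |

(standard deviation of a reading: 0.5 percentage points)

1. how much G there is at 2.0 d, in percent of the L charged
2. how much E there is at 2.0 d, in percent of the L charged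
3. how much D there is at 2.0 d, in percent of the L charged

Will L be gone from the flask by the asked time? Read as first order, the missing part of the eta run falls with a constant k of 0.472 /h. That is a half-life of 1.47 h, much shorter than 48 h.

What do you carry over? G lags, reading 12.0% at 8.00 h, so I take the eta run's G readings from 15.0 h on. Their mean is 13.9%, which I call the plateau share of G, P.

What error does replacing the curve by its mean make? The mean of these readings carries 0.29 percentage points from scatter. G moves by 0.3 points from 15.0 h to 40.0 h, less than the scatter of one reading, so these eta readings show no drift beyond their scatter.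

You ran one charge, so why trust it at 1.8 M? The eta run was made at one charge and does not show whether the split holds at another, so this is my assumption, and the flask tests it. On timing, suppose rates fell in step with the charge: 15.0 h stretches to 20.8 h, still shorter than 48 h. The same means give me E 50.1% and D 36.1%, with G at P.

The forecast gives G 13.9%, E 50.1% and D 36%, reading the products as “stable end points, or at least an equilibrated set”.

The flask gives G 14.3%, E 49.8% and D 35.9%.

    L → E (k = 1.70 × 10⁻⁴ /s)
    E ⇌ D (K = 0.720, k = 0.00270 /s)
    D ⇌ G (K = 0.398, k = 2.62 × 10⁻⁵ /s)

In the flask, the step between D and G, taken by itself, has a relaxation half-life of 0.0872 d, both ways together, and its forward rate by itself gives D a half-life of 0.31 d, short against 2.0 d. So 2.0 d spans 22.9 relaxation half-lives of this step, and the flask's G stands at 14.2% at 1.00 d and 14.3% at 2.00 d, with G/D at 0.398 against K of 0.398 (thermodynamic control). The reading P of 13.9% lies 0.40 points below the flask's G, and a second flask, charged with 1.1 M of L, holds G 14.3% at 2.00 d.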